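## Structural features

The target is a C40 bis-labdane: two decalin diterpenoid units (labdane numbering, unprimed and primed) joined only by the C14=C15' double bond. C14 still carries the C15 formyl group, so the link is an (E)-2-alkyl-2-enal, formally the crossed aldol condensation product of two labdan-15-als. Each unit has the quaternary C4 (α-methyl, β-carboxyl C19), the angular C10 methyl, the exocyclic C8=C17 methylene on ring B and, at C9, a five-carbon chain with the C13 methyl centre (13S and 13'S). The units differ only at C5: the unprimed decalin is trans-fused (4S,5R,9S,10R), whereas the primed one is cis-fused with H5' on the face of the C10' methyl (4'S,5'S,9'S,10'R). In each decalin C4, C5, C10 and C9 are four adjacent stereocentres, two of them quaternary, and C9 stands next to the sp2 carbon C8. Fragile groups are the enal (base, nucleophiles, oxidants), the two exocyclic methylenes (acid moves them into the ring) and the neopentyl carboxyls, which cannot be freed by saponification beside the enal once esterified. The real difficulties are the cis-fused primed half, with the row C10' (quaternary), C9', C8' and no natural precursor, and the joining of two almost identical aldehydes in one sense only. The key step uses ring B' of the primed half: C8' is held as a ketone conjugated to a C9'=C10' double bond, so that C10' accepts the methyl group and C9' the C11'–C15' chain.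

## Logic of the disconnections

30 goes back to 29 by cutting the two ester O–C bonds at C19 and C19'. The axial carboxyls must travel masked through organometallic and basic steps, and the mask has to fall off by attack remote from the hindered carbonyl. The gain is that all C–C chemistry runs on neutral esters. The demand is a fluoride-triggered fragmentation at the end that spares the enal and both methylenes.

29 goes back through 27 to 24 and 20 by cutting C14=C15' (retro-aldol condensation). This is the only bond between the halves and both sides are aldehyde-level carbons, so it splits the molecule into two C20 pieces. Because the two aldehydes are nearly identical, direction must come from a preformed nucleophile: the unprimed partner reacts as the lithiated imine 25 made from 24, the primed partner as the free aldehyde 20. The elimination must give the (E) alkene.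

24 goes back through 23 and 22 to 21 by functional-group changes only. 21 already has the five stereocentres and twenty carbons of the unprimed half. The demand is an esterification of the hindered acid that leaves the primary alcohol alone, and an oxidation that stops at the aldehyde.

20 goes back through 19 and 18 to 17 by cutting C8'=C17' (carbonyl methylenation) and lowering C15' to the silyl ether. A ketone at C8' is what allows bonds to be made at C9' and C10'. The methylenation must not epimerise C9', and the silyl ether must be removed without loss of the ester.

17 goes back to 9, 15 and a methyl nucleophile by cutting C10'–C20' and C9'–C11'. Both bonds start from the two carbons of an enone C=C, and a conjugate addition produces exactly the enolate needed for the second bond. This removes the chain, the angular methyl and two stereocentres in one operation. The demands are methyl entry syn to H5', alkylation at C9' on the convex face before the enolate equilibrates, and a precursor 9 in which H5' is cis to the ester. No equilibration or reprotonation at C9' is planned: the alkylation itself should give the required epimer, and protonation of the enolate would occur from the same face and give the wrong one.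

15 goes back through 14, 13 and 11 to 10 by replacing C11'–I with C11'–CO2H (one carbon more) and then by alkene cleavage. 10 supplies the C13' methyl centre in the right sense but is one carbon too long on the alkene side, and ozonolysis with decarboxylative iodination trims it. The radical step must not touch the stereocentre.

9 goes back through 8 and 7 to 6 and 5 with no skeletal bond cut: ring B' comes from an anisole ring by Birch reduction. This makes C4' a benzylic quaternary carbon, which is easy to build. C5' arises only when the enone moves into conjugation and is not strongly biased, so separation and recycling are planned. The ester is put on after the Birch reduction (an ester would be reduced) but before the ketone is unmasked (the free β,γ-unsaturated acid would lactonise onto C10').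

5 goes back through 4 and 3 to 2 and 1: the C4'–C19' bond is treated as C4'–vinyl, formed by adding hydrogen and a vinyl group across the exocyclic alkene of 2. This builds the quaternary centre catalytically and enantioselectively from a commercial tetralone. It demands high enantioselectivity and an oxidative cleavage that spares the anisole ring.

## Other disconnections considered

Alternative 1: The cut removes C5–C10 and C8–C9 of the trans-fused unit at once and leads to the acyclic triene imide A2. In A2 an (S)-4-benzyl-oxazolidinone-bound (E)-3-methyl-2-enoyl group (C9=C10) is tied through C1–C4 to a terminal diene (C5=C6–C7=C8). Forward, Me2AlCl chelates the imide and an intramolecular Diels–Alder reaction through the endo transition state closes rings A and B to the trans-fused adduct A1.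
- In its favour: one concerted step sets C5, C9 and C10 together, the absolute sense comes from a cheap recoverable auxiliary, and the trans half would be made without a natural product. On that last point it is better than the chosen plan, which buys that half as 21.
- Against it here: the dienophile is β,β-disubstituted and must form a quaternary carbon, so the cycloaddition should be slow. A1 has no C17 and no function at C8, carries a surplus C6=C7 alkene, has two identical esters at C4 that must be told apart, and holds only C11 of the chain. Well over ten steps would separate A1 from 23.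
- Comparison: structurally it addresses the other half, and an endo closure cannot give the cis fusion of the primed unit, so it could replace the purchase of 21 but not step 12. Mechanistically it is the equal or the better in predictability of relative configuration (one concerted step against two successive polar bond formations). In step economy it is clearly longer for this target.

Alternative 2: The cut removes C4–C5 and C9–C10 of the trans-fused unit and leads to the acyclic (E,E)-polyene 2-methyl-3-oxo ester A4, which already holds the whole chain with C13. Forward, Mn(OAc)3 (trivalent manganese) oxidises the keto ester to the C4 radical, which closes ring A onto C5 and then ring B from C10 onto C9 through chair-like transition states. Cu(OAc)2 (divalent copper) oxidises the C8 radical to the exocyclic alkene of A3.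
- In its favour: two rings, four stereocentres, the axial ester and C8=C17 in one non-basic operation. In bonds and rings formed per step it is better than the chosen key step, and it makes the trans half from simple chemicals.
- Against it here: the chair–chair cascade is inherently trans-selective and cannot give the primed half. A3 keeps a C3 ketone to be removed next to a quaternary carbon, the 8-phenylmenthyl ester on the axial C19 is very hard to cleave, C7=C8 alkene isomers are to be expected, and A4 needs two trisubstituted (E)-alkenes.
- Comparison: as a source of the unprimed unit it loses to the two steps from 21 on step count but wins on independence from an isolated natural product. As a replacement for step 12 it fails on ring-fusion stereochemistry. Mechanistically its radical steps are less sensitive to steric hindrance at quaternary carbons than the enolate alkylation of step 12, a point on which it is the better.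

Alternative 3: The cut removes only C9'–C10' of the primed unit. Ring B' is opened to the 3-methylcyclohexenone A6 (ring A' with C4' and C5' in place), which carries at C5' a tether ending in an allylsilane (Si–C17'H2–C8'=C9'). Forward, EtAlCl2 activates the enone, C9' adds to C10', loss of silicon creates C8'=C17', and because the tether is anchored at C5' the new ring can only be cis-fused (A5).
- In its favour: it targets the same half as step 12 and is its equal in setting C9' and C10' in one step. It is better in that the exocyclic methylene appears directly (no C8' ketone, no epimerisable C9' stage, no methylenation), no stoichiometric copper or HMPA is used, and no hindered enolate has to be alkylated intermolecularly.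
- Against it here: A5 bears a C2' ketone that the target lacks, and its removal costs about three steps beside the exocyclic alkene. The chain with C13' must be carried from the start, so convergence is lost. The C8'=C9' geometry that decides C9' has to be built selectively, and A6 needs the same C4'/C5' relationship as 9 on a monocyclic enone, where it is no easier to control.
- Comparison: structurally both reach the cis-fused ring B' with its three substituents in a row, the chosen step by two intermolecular bonds to a preformed bicycle, this one by a ring closure. Mechanistically both are conjugate additions with the roles exchanged, and the intramolecular version is probably the more reliable way to form the quaternary centre. In step economy, what is saved after the key step is spent before it and on the deoxygenation, so the chosen plan should be shorter by a few steps and more convergent.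

Key step: step 12

Assumption: the trans-fused half is taken from the chiral pool as (13S)-imbricatolic acid (21), a catalogue natural product believed (not verified here) to match C4, C5, C9, C10 and C13 of the target; only the cis-fused half is built from simple chemicals.

Step 1
Reactants: 1 6-methoxy-1-tetralone
Product: 2 6-methoxy-1-methylidene-1,2,3,4-tetrahydronaphthalene
Conditions: Ph3PCH3Br, KOtBu, THF, 0 °C → rt
Reagents that add atoms: methyltriphenylphosphonium bromide, C[P+](c1ccccc1)(c1ccccc1)c1ccccc1.[Br-]
Why: Wittig methylenation of an aryl ketone with the non-stabilised ylide; the styrene is handled without acid so that the double bond does not move into the ring.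

Step 2
Reactants: 2 6-methoxy-1-methylidene-1,2,3,4-tetrahydronaphthalene
Product: 3 (R)-1-ethenyl-6-methoxy-1-methyl-1,2,3,4-tetrahydronaphthalene
Conditions: ethylene (1 atm), [Ni(η3-C3H5)Br]2 (cat.), phosphoramidite ligand from BINOL and bis(1-phenylethyl)amine (cat.; enantiomer giving (R)-3), Na[B(3,5-(CF3)2C6H3)4] (cat.), CH2Cl2, −70 °C
Reagents that add atoms: ethylene, C=C
Why: Nickel-catalysed asymmetric hydrovinylation of a 1,1-disubstituted styrene, a reaction type established for 1-methylidene-tetralins: the cationic nickel hydride adds to the exocyclic alkene to give the tertiary benzylic nickel alkyl, ethylene inserts and β-hydride elimination releases the vinyl group, which creates the quaternary centre (the later C4'). The phosphoramidite decides the face, and the ligand enantiomer that leads to (R)-3 is used, both being accessible.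

Step 3
Reactants: 3 (R)-1-ethenyl-6-methoxy-1-methyl-1,2,3,4-tetrahydronaphthalene
Product: 4 (S)-6-methoxy-1-methyl-1,2,3,4-tetrahydronaphthalene-1-carbaldehyde
Conditions: OsO4 (cat.), NaIO4, 2,6-lutidine, dioxane/H2O, rt
Reagents that add atoms: sodium periodate (aldehyde oxygen, relayed through OsO4), [Na+].[O-]I(=O)(=O)=O
Why: Lemieux–Johnson cleavage: osmylation of the only alkene and periodate cleavage of the diol give the aldehyde, with 2,6-lutidine suppressing over-oxidation; ozone is avoided because of the electron-rich anisole ring. The quaternary centre has no α-hydrogen and cannot epimerise.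

Step 4
Reactants: 4 (S)-6-methoxy-1-methyl-1,2,3,4-tetrahydronaphthalene-1-carbaldehyde
Product: 5 (S)-6-methoxy-1-methyl-1,2,3,4-tetrahydronaphthalene-1-carboxylic acid
Conditions: NaClO2, NaH2PO4, 2-methyl-2-butene, t-BuOH/H2O, rt
Reagents that add atoms: sodium chlorite, [Na+].[O-]Cl=O
Why: Pinnick oxidation of the hindered aldehyde to the acid; 2-methyl-2-butene removes HOCl and so protects the anisole ring from chlorination.

Step 5
Reactants: 5 (S)-6-methoxy-1-methyl-1,2,3,4-tetrahydronaphthalene-1-carboxylic acid
Product: 6 (S)-6-methoxy-1-methyl-1,2,3,4,5,8-hexahydronaphthalene-1-carboxylic acid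
Conditions: Li, NH3 (l), THF, t-BuOH, −78 → −33 °C; NH4Cl; extraction at pH 5, 0 °C
Reagents that add atoms: none
Why: Birch reduction: the lithium carboxylate is not reduced (an ester would be, which is why the acid is reduced first), and the anisole ring is protonated at the two ring carbons ortho and meta to the methoxy group that are not ring-fusion carbons, giving the enol ether and the tetrasubstituted C5'=C10' alkene. The cold work-up near pH 5 frees the acid without hydrolysing the enol ether.

Step 6
Reactants: 6 (S)-6-methoxy-1-methyl-1,2,3,4,5,8-hexahydronaphthalene-1-carboxylic acid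
Product: 7 2-(trimethylsilyl)ethyl (S)-6-methoxy-1-methyl-1,2,3,4,5,8-hexahydronaphthalene-1-carboxylate
Conditions: Me3SiCH2CH2OH, PPh3, DIAD, THF, 0 °C → rt
Reagents that add atoms: 2-(trimethylsilyl)ethanol, C[Si](C)(C)CCO
Why: Mitsunobu esterification, in which the hindered carboxylate is the nucleophile and attacks the activated primary alcohol, so the congested carbonyl carbon is not involved and the neutral conditions spare the enol ether. Esterifying before the ketone is unmasked prevents the free β,γ-unsaturated acid from closing a γ-lactone onto C10' under acid.

Step 7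
Reactants: 7 2-(trimethylsilyl)ethyl (S)-6-methoxy-1-methyl-1,2,3,4,5,8-hexahydronaphthalene-1-carboxylate
Product: 9 2-(trimethylsilyl)ethyl (1S,8aS)-1-methyl-6-oxo-1,2,3,4,6,7,8,8a-octahydronaphthalene-1-carboxylate, via β,γ-unsaturated ketone 8 (not isolated)
Conditions: 2 M aq. HCl, THF, rt
Reagents that add atoms: water, O
Why: Acid hydrolysis of the enol ether gives 8, which moves into conjugation through its dienol by protonation at C5'; the TMSE ester is stable to dilute acid. C5' is created here under equilibrating conditions: the wanted epimer has ring A as a chair with H5' axial, the ester equatorial and the 4'α-methyl axial, while the other epimer has ester and methyl exchanged. Because the two should be close in energy, 9 is separated by chromatography and its C5' epimer is re-equilibrated with DBU and recycled.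

Step 8
Reactants: 10 (S)-citronellol
Product: 11 (S)-tert-butyl[(3,7-dimethyloct-6-en-1-yl)oxy]dimethylsilane
Conditions: TBSCl, imidazole, CH2Cl2, rt
Reagents that add atoms: tert-butyldimethylsilyl chloride, CC(C)(C)[Si](C)(C)Cl
Why: Standard silylation of the primary alcohol; the TBS ether survives ozone, chlorite, the radical iodination and the enolate chemistry of step 12.

Step 9
Reactants: 11 (S)-tert-butyl[(3,7-dimethyloct-6-en-1-yl)oxy]dimethylsilane
Product: 13 (S)-6-[(tert-butyldimethylsilyl)oxy]-4-methylhexanal, via ozonide 12 (not isolated)
Conditions: O3, CH2Cl2, −78 °C; PPh3, −78 °C → rt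
Reagents that add atoms: ozone, [O-][O+]=O
Why: Ozonolysis of the trisubstituted alkene and reduction of the ozonide 12 with PPh3 give the aldehyde and acetone; the stereocentre is remote and untouched.

Step 10
Reactants: 13 (S)-6-[(tert-butyldimethylsilyl)oxy]-4-methylhexanal
Product: 14 (S)-6-[(tert-butyldimethylsilyl)oxy]-4-methylhexanoic acid
Conditions: NaClO2, NaH2PO4, 2-methyl-2-butene, t-BuOH/H2O, rt
Reagents that add atoms: sodium chlorite, [Na+].[O-]Cl=O
Why: Pinnick oxidation to the acid under buffered conditions that leave the silyl ether intact.

Step 11
Reactants: 14 (S)-6-[(tert-butyldimethylsilyl)oxy]-4-methylhexanoic acid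
Product: 15 (R)-tert-butyl[(5-iodo-3-methylpentyl)oxy]dimethylsilane
Conditions: PhI(OAc)2, I2, hν (tungsten lamp), cyclohexane, reflux
Reagents that add atoms: iodine, II
Why: Hunsdiecker-type iododecarboxylation with PhI(OAc)2/I2 under light: the acyl hypoiodite fragments to CO2 and a primary alkyl radical, which is captured by iodine. This removes the one surplus carbon and leaves the methyl-bearing centre, two carbons from the radical, untouched (its descriptor changes from S to R only because iodine changes the priorities).

Step 12
Reactants: 9 2-(trimethylsilyl)ethyl (1S,8aS)-1-methyl-6-oxo-1,2,3,4,6,7,8,8a-octahydronaphthalene-1-carboxylate; 15 (R)-tert-butyl[(5-iodo-3-methylpentyl)oxy]dimethylsilane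
Product: 17 2-(trimethylsilyl)ethyl (13'S)-15'-(tert-butyldimethylsilyloxy)-8'-oxo-17'-nor-5'β-labdan-19'-oate, via lithium C8'–C9' enolate 16 (not isolated)
Conditions: Me2CuLi (from CuI and MeLi), Et2O, −20 → 0 °C; then THF, HMPA, 15 (excess), −20 °C → rt; NH4Cl
Reagents that add atoms: methyllithium (delivered as Me2CuLi), [Li]C
Why: Three-component conjugate addition–enolate alkylation, whose closest known reaction type is the cuprate methylation of ring-fusion octalones with alkylation of the regiospecific enolate. Me2CuLi (monovalent copper) forms a π complex with the enone, oxidative addition gives the C10' adduct (trivalent copper) and reductive elimination forms C10'–C20', leaving the C8'–C9' lithium enolate 16; in THF/HMPA this enolate displaces iodide from the primary carbon of 15 (SN2) to form C9'–C11', and no ring is closed. At C10', ring A of 9 is a chair with H5' axial, so the 4'α-methyl is axial and blocks the α face (a methyl entering there would end syn-diaxial to it), while the face syn to H5' is open, which gives the cis ring fusion that cuprates normally give with such enones. At C9', the cis-fused enolate can only adopt the half-chair with C10'–C1' axial on ring B (the other one would force the 4'α-methyl under ring B), so the electrophile enters axially, anti to C10'–C1' and on the convex β face, and places the chain β (9'α-H) as the target requires. The step needs C- rather than O-alkylation, and alkylation before the enolate equilibrates towards C7' or is protonated; the regiodefined enolate, HMPA and an excess of the unhindered primary iodide secure this, and the neopentyl TMSE ester and the TBS ether are inert to both reagents. Because the two C9' epimers of 17 should be close in energy and protonation of 16 would occur from the same β face (giving the wrong epimer), 17 is neither equilibrated nor reprotonated but carried on under non-basic conditions.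

Step 13
Reactants: 17 2-(trimethylsilyl)ethyl (13'S)-15'-(tert-butyldimethylsilyloxy)-8'-oxo-17'-nor-5'β-labdan-19'-oate
Product: 18 2-(trimethylsilyl)ethyl (13'S)-15'-(tert-butyldimethylsilyloxy)-5'β-labd-8'(17')-en-19'-oate
Conditions: Zn, CH2Br2, TiCl4 (reagent pre-formed in THF), CH2Cl2, 0 °C → rt
Reagents that add atoms: dibromomethane, BrCBr
Why: Takai–Lombardo methylenation: the titanium–zinc methylene reagent is not basic, so the kinetically set and epimerisable C9' centre is preserved, and it reacts with the ketone in preference to the hindered ester. Silyl ether and TMSE ester are unaffected.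

Step 14
Reactants: 18 2-(trimethylsilyl)ethyl (13'S)-15'-(tert-butyldimethylsilyloxy)-5'β-labd-8'(17')-en-19'-oate
Product: 19 2-(trimethylsilyl)ethyl (13'S)-15'-hydroxy-5'β-labd-8'(17')-en-19'-oate
Conditions: camphorsulfonic acid (cat.), MeOH/CH2Cl2, 0 °C
Reagents that add atoms: none
Why: Acid-catalysed methanolysis removes the primary TBS ether; fluoride is avoided here because it would also cleave the TMSE ester, and the conditions are too mild to move the exocyclic double bond.

Step 15
Reactants: 19 2-(trimethylsilyl)ethyl (13'S)-15'-hydroxy-5'β-labd-8'(17')-en-19'-oate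
Product: 20 2-(trimethylsilyl)ethyl (13'S)-15'-oxo-5'β-labd-8'(17')-en-19'-oate
Conditions: TEMPO (cat.), PhI(OAc)2, CH2Cl2, rt
Reagents that add atoms: none
Why: Oxoammonium (TEMPO) oxidation with PhI(OAc)2 as terminal oxidant stops at the aldehyde and uses no base; C13' is β to the new carbonyl and cannot epimerise.

Step 16
Reactants: 21 (13S)-imbricatolic acid
Product: 22 2-(trimethylsilyl)ethyl (13S)-15-hydroxylabd-8(17)-en-19-oate
Conditions: Me3SiCH2CH2OC(=NH)CCl3, toluene, reflux
Reagents that add atoms: 2-(trimethylsilyl)ethyl 2,2,2-trichloroacetimidate, C[Si](C)(C)CCOC(=N)C(Cl)(Cl)Cl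
Why: Promoter-free esterification with a trichloroacetimidate: the carboxylic acid protonates the imidate and the ion pair collapses at the β-silyl-stabilised carbon, so the hindered axial carbonyl is never attacked. The primary alcohol is not acidic enough to activate the imidate and stays free, which a Mitsunobu reaction would not allow.

Step 17
Reactants: 22 2-(trimethylsilyl)ethyl (13S)-15-hydroxylabd-8(17)-en-19-oate
Product: 23 2-(trimethylsilyl)ethyl (13S)-15-oxolabd-8(17)-en-19-oate
Conditions: TEMPO (cat.), PhI(OAc)2, CH2Cl2, rt
Reagents that add atoms: none
Why: The same oxoammonium oxidation as in step 15; it stops at the aldehyde and leaves the exocyclic alkene and C13 untouched.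

Step 18
Reactants: 23 2-(trimethylsilyl)ethyl (13S)-15-oxolabd-8(17)-en-19-oate
Product: 24 N-cyclohexyl (E)-aldimine of 23 (C15=N)
Conditions: cyclohexylamine, MgSO4, Et2O, 0 °C → rt
Reagents that add atoms: cyclohexylamine, NC1CCCCC1
Why: Condensation of the aldehyde with a primary amine gives the N-cyclohexyl aldimine, the aza-enolate precursor for the directed aldol; MgSO4 removes the water.

Step 19
Reactants: 24 N-cyclohexyl (E)-aldimine of 23 (C15=N); 20 2-(trimethylsilyl)ethyl (13'S)-15'-oxo-5'β-labd-8'(17')-en-19'-oate
Product: 27 aldol adduct (β-hydroxy aldehyde; C14–C15' bond; both acids as 2-(trimethylsilyl)ethyl esters), via lithium aza-enolate 25 (not isolated), via lithium alkoxide of the β-hydroxy imine 26 (not isolated)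
Conditions: LiN(iPr)2, THF, −78 → 0 °C; 20, −78 °C; then aq. AcOH/NaOAc (pH 4.5), THF, 0 °C → rt
Reagents that add atoms: water, O
Why: Wittig directed aldol reaction: LiN(iPr)2 deprotonates the imine at C14, its only α position, and the aza-enolate 25 adds to the aldehyde 20 at −78 °C faster than it deprotonates it, which fixes which partner is donor and which is acceptor. The chelated lithium alkoxide 26 is hydrolysed in buffered acid to the aldol 27; the new centres at C14 and C15' form as a mixture that is removed in step 20.

Step 20
Reactants: 27 aldol adduct (β-hydroxy aldehyde; C14–C15' bond; both acids as 2-(trimethylsilyl)ethyl esters)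
Product: 29 bis[2-(trimethylsilyl)ethyl] ester of the target (E)-enal, via β-mesyloxy aldehyde 28 (not isolated)
Conditions: MsCl, Et3N, CH2Cl2, 0 °C → rt
Reagents that add atoms: none
Why: Mesylation of the secondary alcohol and E1cB elimination through the aldehyde enolate give the trisubstituted enal. The (E) isomer, with the formyl group trans to C14', is the more stable one for a 2-alkyl-2-enal and should predominate; C13 and C13' carry no acidic hydrogen under these conditions.

Step 21
Reactants: 29 bis[2-(trimethylsilyl)ethyl] ester of the target (E)-enal
Product: 30 target diacid CNP0229303.1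
Conditions: (Me2N)3S+ Me3SiF2− (TASF), DMF, 0 °C → rt; cold 0.1 M HCl work-up
Reagents that add atoms: none
Why: Fluoride attacks silicon of each 2-(trimethylsilyl)ethyl ester and the fragment leaves as ethylene and fluorotrimethylsilane, so both hindered carboxylates are released without attack at their carbonyl groups. The anhydrous fluoride source and the cold work-up are chosen to spare the enal and the exocyclic alkenes.

## Compound list

1 | 6-methoxy-1-tetralone (6-methoxy-3,4-dihydronaphthalen-1(2H)-one) | COc1ccc2C(=O)CCCc2c1 | starting material
2 | 6-methoxy-1-methylidene-1,2,3,4-tetrahydronaphthalene | COc1ccc2C(=C)CCCc2c1 | intermediate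
3 | (R)-1-ethenyl-6-methoxy-1-methyl-1,2,3,4-tetrahydronaphthalene | COc1ccc2c(c1)CCC[C@]2(C)C=C | intermediate
4 | (S)-6-methoxy-1-methyl-1,2,3,4-tetrahydronaphthalene-1-carbaldehyde | COc1ccc2c(c1)CCC[C@]2(C)C=O | intermediate
5 | (S)-6-methoxy-1-methyl-1,2,3,4-tetrahydronaphthalene-1-carboxylic acid | COc1ccc2c(c1)CCC[C@]2(C)C(=O)O | intermediate
6 | (S)-6-methoxy-1-methyl-1,2,3,4,5,8-hexahydronaphthalene-1-carboxylic acid | COC1=CCC2=C(C1)CCC[C@]2(C)C(=O)O | intermediate
7 | 2-(trimethylsilyl)ethyl (S)-6-methoxy-1-methyl-1,2,3,4,5,8-hexahydronaphthalene-1-carboxylate | COC1=CCC2=C(C1)CCC[C@]2(C)C(=O)OCC[Si](C)(C)C | intermediate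
8 | 2-(trimethylsilyl)ethyl (S)-1-methyl-6-oxo-1,2,3,4,5,6,7,8-octahydronaphthalene-1-carboxylate (β,γ-unsaturated ketone, not isolated) | O=C1CCC2=C(C1)CCC[C@]2(C)C(=O)OCC[Si](C)(C)C | intermediate
9 | 2-(trimethylsilyl)ethyl (1S,8aS)-1-methyl-6-oxo-1,2,3,4,6,7,8,8a-octahydronaphthalene-1-carboxylate (8'-oxo-9'(10')-ene; H5' cis to the ester) | O=C1CC[C@H]2C(=C1)CCC[C@]2(C)C(=O)OCC[Si](C)(C)C | intermediate
10 | (S)-citronellol ((S)-3,7-dimethyloct-6-en-1-ol) | C[C@@H](CCC=C(C)C)CCO | starting material
11 | (S)-tert-butyl[(3,7-dimethyloct-6-en-1-yl)oxy]dimethylsilane | C[C@@H](CCC=C(C)C)CCO[Si](C)(C)C(C)(C)C | intermediate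
12 | ozonide of 11: 5-[(S)-5-(tert-butyldimethylsilyloxy)-3-methylpentyl]-3,3-dimethyl-1,2,4-trioxolane (not isolated) | CC1(C)OOC(CC[C@H](C)CCO[Si](C)(C)C(C)(C)C)O1 | intermediate
13 | (S)-6-[(tert-butyldimethylsilyl)oxy]-4-methylhexanal | C[C@@H](CCC=O)CCO[Si](C)(C)C(C)(C)C | intermediate
14 | (S)-6-[(tert-butyldimethylsilyl)oxy]-4-methylhexanoic acid | C[C@@H](CCC(=O)O)CCO[Si](C)(C)C(C)(C)C | intermediate
15 | (R)-tert-butyl[(5-iodo-3-methylpentyl)oxy]dimethylsilane | CC(C)(C)[Si](C)(C)OCC[C@@H](C)CCI | intermediate
16 | lithium C8'–C9' enolate of the cis-fused 10'-methyl adduct: 2-(trimethylsilyl)ethyl (1S,4aS,8aS)-6-(lithiooxy)-1,4a-dimethyl-1,2,3,4,4a,7,8,8a-octahydronaphthalene-1-carboxylate (not isolated) | [Li]OC1=C[C@@]2(C)CCC[C@](C)(C(=O)OCC[Si](C)(C)C)[C@H]2CC1 | intermediate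
17 | 2-(trimethylsilyl)ethyl (13'S)-15'-(tert-butyldimethylsilyloxy)-8'-oxo-17'-nor-5'β-labdan-19'-oate (cis-fused: H5'β, 10'β-methyl, 9'α-H with the chain β, 4'α-methyl, 4'β-ester) | CC(C)(C)[Si](C)(C)OCC[C@@H](C)CC[C@H]1C(=O)CC[C@H]2[C@]1(C)CCC[C@]2(C)C(=O)OCC[Si](C)(C)C | intermediate
18 | 2-(trimethylsilyl)ethyl (13'S)-15'-(tert-butyldimethylsilyloxy)-5'β-labd-8'(17')-en-19'-oate (cis-fused, configuration as 17) | CC(C)(C)[Si](C)(C)OCC[C@@H](C)CC[C@H]1C(=C)CC[C@H]2[C@]1(C)CCC[C@]2(C)C(=O)OCC[Si](C)(C)C | intermediate
19 | 2-(trimethylsilyl)ethyl (13'S)-15'-hydroxy-5'β-labd-8'(17')-en-19'-oate | OCC[C@@H](C)CC[C@H]1C(=C)CC[C@H]2[C@]1(C)CCC[C@]2(C)C(=O)OCC[Si](C)(C)C | intermediate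
20 | 2-(trimethylsilyl)ethyl (13'S)-15'-oxo-5'β-labd-8'(17')-en-19'-oate | O=CC[C@@H](C)CC[C@H]1C(=C)CC[C@H]2[C@]1(C)CCC[C@]2(C)C(=O)OCC[Si](C)(C)C | intermediate
21 | (13S)-imbricatolic acid ((13S)-15-hydroxylabd-8(17)-en-19-oic acid; trans-fused, 4S,5R,9S,10R) | C=C1CC[C@@H]2[C@](C)(CCC[C@]2(C)C(=O)O)[C@H]1CC[C@H](C)CCO | starting material
22 | 2-(trimethylsilyl)ethyl (13S)-15-hydroxylabd-8(17)-en-19-oate | C=C1CC[C@@H]2[C@](C)(CCC[C@]2(C)C(=O)OCC[Si](C)(C)C)[C@H]1CC[C@H](C)CCO | intermediate
23 | 2-(trimethylsilyl)ethyl (13S)-15-oxolabd-8(17)-en-19-oate | C=C1CC[C@@H]2[C@](C)(CCC[C@]2(C)C(=O)OCC[Si](C)(C)C)[C@H]1CC[C@H](C)CC=O | intermediate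
24 | N-cyclohexyl (E)-aldimine of 23 (C15=N) | C=C1CC[C@@H]2[C@](C)(CCC[C@]2(C)C(=O)OCC[Si](C)(C)C)[C@H]1CC[C@H](C)C/C=N/C1CCCCC1 | intermediate
25 | lithium aza-enolate of 24 (C14=C15–N(Li)-cyclohexyl; not isolated) | C=C1CC[C@@H]2[C@](C)(CCC[C@]2(C)C(=O)OCC[Si](C)(C)C)[C@H]1CC[C@H](C)C=CN([Li])C1CCCCC1 | intermediate
26 | lithium alkoxide of the β-hydroxy imine (C14–C15' bond formed; mixture at C14 and C15'; not isolated) | C=C1CC[C@@H]2[C@](C)(CCC[C@]2(C)C(=O)OCC[Si](C)(C)C)[C@H]1CC[C@H](C)C(C=NC1CCCCC1)C(O[Li])C[C@@H](C)CC[C@H]1C(=C)CC[C@H]2[C@]1(C)CCC[C@]2(C)C(=O)OCC[Si](C)(C)C | intermediate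
27 | aldol adduct: C14 (bearing the C15 formyl group) bonded to C15'(OH); mixture at C14 and C15'; both C19 acids as 2-(trimethylsilyl)ethyl esters | C=C1CC[C@@H]2[C@](C)(CCC[C@]2(C)C(=O)OCC[Si](C)(C)C)[C@H]1CC[C@H](C)C(C=O)C(O)C[C@@H](C)CC[C@H]1C(=C)CC[C@H]2[C@]1(C)CCC[C@]2(C)C(=O)OCC[Si](C)(C)C | intermediate
28 | β-mesyloxy aldehyde (15'-O-methanesulfonate of 27; not isolated) | C=C1CC[C@@H]2[C@](C)(CCC[C@]2(C)C(=O)OCC[Si](C)(C)C)[C@H]1CC[C@H](C)C(C=O)C(OS(C)(=O)=O)C[C@@H](C)CC[C@H]1C(=C)CC[C@H]2[C@]1(C)CCC[C@]2(C)C(=O)OCC[Si](C)(C)C | intermediate
29 | bis[2-(trimethylsilyl)ethyl] ester of the target (E)-enal (C14=C15', formyl trans to C14') | C=C1CC[C@@H]2[C@](C)(CCC[C@]2(C)C(=O)OCC[Si](C)(C)C)[C@H]1CC[C@H](C)/C(C=O)=C\C[C@@H](C)CC[C@H]1C(=C)CC[C@H]2[C@]1(C)CCC[C@]2(C)C(=O)OCC[Si](C)(C)C | intermediate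
30 | CNP0229303.1: (E)-enal diacid, unprimed half trans-fused, primed half cis-fused | C=C1CC[C@@H]2[C@](C)(CCC[C@]2(C)C(=O)O)[C@H]1CC[C@H](C)/C(C=O)=C\C[C@@H](C)CC[C@H]1C(=C)CC[C@H]2[C@]1(C)CCC[C@]2(C)C(=O)O | target

Total step count: 21 steps. Longest linear sequence: 14 steps (steps 1–7, 12–15, 19, 20, 21).

## Least certain steps

**Step 12 (key step).** Most likely to go wrong: slow methyl transfer to the hindered β,β-disubstituted enone, and proton transfer instead of C-alkylation of the copper-containing enolate, which would return the unalkylated cis-ketone or allow migration of the enolate towards C7'. Fallback (sets out from 9, returns at 17): the cuprate addition is run with TMSCl/Et3N so that the enolate is trapped as the trimethylsilyl enol ether F1, which is isolated. MeLi in THF then releases the copper-free lithium enolate 16, which is alkylated with 15 in THF/HMPA to give 17.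

**Step 7.** Most likely to go wrong: poor facial selectivity in the protonation at C5', or an equilibrium that lies on the side of the unwanted epimer, because an axial ester costs less than an axial methyl on ring A; repeated recycling would then waste material. Fallback (sets out from 7, returns at 9): 7 is transketalised with ethane-1,2-diol and oxalic acid to the 5'(10')-ene dioxolane F2 without moving the double bond. Hydrogenation with [Ir(cod)(PCy3)(py)]PF6, directed by the ester carbonyl, adds both hydrogens on the ester face and gives the cis-fused ketal F3 with H5' already cis to the ester. Mild aqueous acid frees the cis-decalone F4, thermodynamic silylation (TMSCl, Et3N, NaI) gives the C8'=C9' silyl enol ether F5, and Saegusa–Ito oxidation with Pd(OAc)2 returns 9 with C5' untouched.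

**Step 2.** Most likely to go wrong: insufficient enantioselectivity, or isomerisation of the exocyclic alkene to the endocyclic 1-methyl-3,4-dihydronaphthalene by the nickel hydride before ethylene is taken up. Fallback (sets out from 1, returns at 5): reductive cyanation of 1 with TosMIC and KOtBu gives the racemic nitrile F6, and methylation (LiN(iPr)2, MeI) gives the racemic quaternary nitrile F7. Hydrolysis (KOH, ethylene glycol, 180 °C) gives the racemic acid F8, which is resolved by crystallisation of its salt F9 with 1-phenylethylamine (the enantiomer with which the (S)-acid crystallises, chosen by trial); acidification returns 5.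

**Step 19.** Most likely to go wrong: proton transfer from the enolisable acceptor 20 to the aza-enolate, which regenerates both partners and opens the way to self-condensation, or retro-aldol cleavage during the hydrolysis of the imine. Fallback (sets out from 23, returns at 27): 23 is converted into its trimethylsilyl enol ether F10 (TMSCl, Et3N, NaI, MeCN) and added to 20 with BF3·OEt2 at −78 °C (Mukaiyama aldol), a non-basic addition in which 20 cannot be enolised; aqueous work-up gives 27.

**Step 13.** Most likely to go wrong: incomplete conversion of the hindered ketone, or epimerisation at C9' if enolisation competes with methylene transfer. Fallback (sets out from 17, returns at 18): Peterson olefination. Me3SiCH2Li with CeCl3 adds to the ketone without enolising it to give the β-hydroxysilane F11, and KH in THF (syn elimination) gives 18.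

## Further compounds

F1 | step 12 | 2-(trimethylsilyl)ethyl (1S,4aS,8aS)-1,4a-dimethyl-6-(trimethylsilyloxy)-1,2,3,4,4a,7,8,8a-octahydronaphthalene-1-carboxylate (silyl enol ether of the cis-fused 10'-methyl adduct) | C[Si](C)(C)OC1=C[C@@]2(C)CCC[C@](C)(C(=O)OCC[Si](C)(C)C)[C@H]2CC1
F2 | step 7 | 2-(trimethylsilyl)ethyl (S)-6,6-(ethylenedioxy)-1-methyl-1,2,3,4,5,6,7,8-octahydronaphthalene-1-carboxylate | O1CCOC12CCC3=C(C2)CCC[C@]3(C)C(=O)OCC[Si](C)(C)C
F3 | step 7 | 2-(trimethylsilyl)ethyl (1S)-6,6-(ethylenedioxy)-1-methyldecahydronaphthalene-1-carboxylate, cis-fused, H4a and H8a on the ester face | O1CCOC12CC[C@H]3[C@@H](C2)CCC[C@]3(C)C(=O)OCC[Si](C)(C)C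
F4 | step 7 | 2-(trimethylsilyl)ethyl (1S)-1-methyl-6-oxodecahydronaphthalene-1-carboxylate, cis-fused, H4a and H8a on the ester face | O=C1CC[C@H]2[C@@H](C1)CCC[C@]2(C)C(=O)OCC[Si](C)(C)C
F5 | step 7 | C8'=C9' trimethylsilyl enol ether of F4 | C[Si](C)(C)OC1=C[C@H]2CCC[C@](C)(C(=O)OCC[Si](C)(C)C)[C@H]2CC1
F6 | step 2 | racemic 6-methoxy-1,2,3,4-tetrahydronaphthalene-1-carbonitrile | N#CC1CCCc2cc(OC)ccc12
F7 | step 2 | racemic 6-methoxy-1-methyl-1,2,3,4-tetrahydronaphthalene-1-carbonitrile | CC1(C#N)CCCc2cc(OC)ccc12
F8 | step 2 | racemic 6-methoxy-1-methyl-1,2,3,4-tetrahydronaphthalene-1-carboxylic acid | CC1(C(=O)O)CCCc2cc(OC)ccc12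
F9 | step 2 | 1-phenylethylammonium (S)-6-methoxy-1-methyl-1,2,3,4-tetrahydronaphthalene-1-carboxylate (hand of the amine not drawn) | COc1ccc2c(c1)CCC[C@]2(C)C(=O)[O-].CC([NH3+])c1ccccc1
F10 | step 19 | trimethylsilyl enol ether of 23 (C14=C15–OSiMe3) | C=C1CC[C@@H]2[C@](C)(CCC[C@]2(C)C(=O)OCC[Si](C)(C)C)[C@H]1CC[C@H](C)C=CO[Si](C)(C)C
F11 | step 13 | β-hydroxysilane from 17: 8'-hydroxy-8'-(trimethylsilylmethyl) adduct | CC(C)(C)[Si](C)(C)OCC[C@@H](C)CC[C@H]1C(O)(C[Si](C)(C)C)CC[C@H]2[C@]1(C)CCC[C@]2(C)C(=O)OCC[Si](C)(C)C
A1 | alternative 1 | trans-fused 6-ene bicycle with C4 dimethyl diester, C10 methyl and C9 acyl (S)-4-benzyl-oxazolidinone | C1C=C[C@@H]2[C@](C)(CCCC2(C(=O)OC)C(=O)OC)[C@H]1C(=O)N1C(=O)OC[C@@H]1Cc1ccccc1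
A2 | alternative 1 | acyclic triene imide: (E)-3-methyl-2-enoyl (S)-4-benzyl-oxazolidinone tethered through C1–C4 (C4 dimethyl diester) to the (E)-terminal diene | C=C/C=C/C(CCC/C(C)=C/C(=O)N1C(=O)OC[C@@H]1Cc1ccccc1)(C(=O)OC)C(=O)OC
A3 | alternative 2 | 8-phenylmenthyl 15-(tert-butyldiphenylsilyloxy)-3-oxolabd-8(17)-en-19-oate | C=C1CC[C@@H]2[C@](C)(CCC(=O)[C@]2(C)C(=O)O[C@@H]3C[C@H](C)CC[C@H]3C(C)(C)c3ccccc3)[C@H]1CC[C@H](C)CCO[Si](C(C)(C)C)(c1ccccc1)c1ccccc1
A4 | alternative 2 | acyclic (E,E)-polyene 2-methyl-3-oxo 8-phenylmenthyl ester with the (13S) silyloxy chain | CC(C(=O)O[C@@H]1C[C@H](C)CC[C@H]1C(C)(C)c1ccccc1)C(=O)CC/C(C)=C/CC/C(C)=C/CC[C@H](C)CCO[Si](C(C)(C)C)(c1ccccc1)c1ccccc1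
A5 | alternative 3 | cis-fused 2'-oxo primed half with C8'=C17', silylated C15' and 2-(trimethylsilyl)ethyl C19' ester | CC(C)(C)[Si](c1ccccc1)(c1ccccc1)OCC[C@@H](C)CC[C@H]1C(=C)CC[C@H]2[C@]1(C)CC(=O)C[C@]2(C)C(=O)OCC[Si](C)(C)C
A6 | alternative 3 | 3-methylcyclohexenone (ring A') with C4' methyl and ester, carrying at C5' the allylsilane tether (C8'=C9' geometry to be chosen to set C9') | CC1=CC(=O)C[C@](C)(C(=O)OCC[Si](C)(C)C)[C@H]1CCC(C[Si](C)(C)C)=CCC[C@H](C)CCO[Si](C(C)(C)C)(c1ccccc1)c1ccccc1
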